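**Retrosynthetic overview**

- The target is (3S,5R,8S,3′R,6′R)-5,8-epoxy-5,8-dihydro-β,ε-carotene-3,3′-diol. Its C40 skeleton, both six-membered rings and C3, C3′, C6′ are those of commercial (3R,3′R,6′R)-lutein 1.
- Disconnection A (last ring, dihydrofuran): the C8–O bond, back to a 5,6-epoxide. This is the plant pathway lutein → lutein 5,6-epoxide → 5,8-furanoid oxide.
- Disconnection B (first ring, oxirane): the C5–O and C6–O bonds, back to the C5=C6 alkene of lutein diacetate 2.
- Forward ring order: oxirane (sets C5 and C6), then dihydrofuran (sets C8, keeps C5), both in one flask. The acetates go on before and come off after.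

Assumption: crystalline all-E lutein from marigold counts as a cheap commercial starting material, and the enantiomer of the acid catalyst that favours 8S is the one used; the sense cannot be predicted, so it is found by a test run.

All operations are run under argon in dim light.

**Step 1**
Reactants: 1 (3R,3′R,6′R)-lutein (all-E)
Product: 2 lutein 3,3′-diacetate
Conditions: Ac2O (6 equiv), pyridine, 20 °C, 12 h
Reagents that add atoms: acetic anhydride, CC(=O)OC(C)=O
Why: Pyridine-mediated O-acylation (nucleophilic acyl substitution) of both secondary alcohols touches no stereocentre, and the esters switch off hydroxyl-directed syn oxygen delivery and attack of the 3-oxygen on C6, deactivate the ε-ring alkene and make the substrate soluble in toluene for ion-pair catalysis.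

**Step 2**
Reactants: 2 lutein 3,3′-diacetate
Product: 4 diacetate of the target, via anti-epoxide diacetate 3 (not isolated)
Conditions: dimethyldioxirane (1.05 equiv, acetone solution), CH2Cl2, −40 °C; evaporate at ≤ 0 °C; then 3,3′-bis(2,4,6-triisopropylphenyl)-1,1′-binaphthyl-2,2′-diyl hydrogen phosphate (5 mol %; enantiomer chosen for the 8S furanoid), toluene, −40 → −20 °C; filter through basic Al2O3; HPLC
Reagents that add atoms: dimethyldioxirane, CC1(C)OO1
Why: Proposed new method: dimethyldioxirane epoxidises the only tetrasubstituted, out-of-conjugation-twisted C5=C6 bond (electrophilic oxygen transfer, the site at which peracids attack carotenoids), and attack on the face anti to the 3-acetoxy group gives 3 and fixes C5 (substrate control is weak, the syn epoxide is expected to be at least as abundant, and its furanoids are removed when 4 is purified); the chiral phosphoric acid then protonates the oxirane, the C6–O bond ionises to a polyenyl cation held as a contact ion pair with the chiral phosphate, and the C5 oxygen closes on C8 with retention at C5 (carotenoid 5,6-epoxide to 5,8-furanoid rearrangement, a 1,3-oxygen shift), the ion pair choosing the C6–C7 rotamer that leads to 8S; the achiral-acid version of this rearrangement is classical but unselective at C8, and the closest known catalyst-controlled reactions are chiral-phosphoric-acid-catalysed asymmetric epoxide openings and rearrangements (asymmetric counteranion-directed catalysis).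

**Step 3**
Reactants: 4 diacetate of the target
Product: 5 target
Conditions: K2CO3 (0.3 equiv), MeOH–THF (2:1), 20 °C
Reagents that add atoms: none
Why: K2CO3-catalysed transesterification with methanol (Zemplén-type deacetylation) removes both acetates, and the dihydrofuran, the polyene and all five stereocentres are stable to mild base.

**Compound list**

1 | (3R,3′R,6′R)-β,ε-carotene-3,3′-diol (all-E lutein) | CC1=C[C@H](O)CC(C)(C)[C@H]1/C=C/C(C)=C/C=C/C(C)=C/C=C/C=C(C)/C=C/C=C(C)/C=C/C1=C(C)C[C@@H](O)CC1(C)C | starting material

2 | (3R,3′R,6′R)-β,ε-carotene-3,3′-diyl diacetate (lutein diacetate) | CC1=C[C@H](OC(C)=O)CC(C)(C)[C@H]1/C=C/C(C)=C/C=C/C(C)=C/C=C/C=C(C)/C=C/C=C(C)/C=C/C1=C(C)C[C@@H](OC(C)=O)CC1(C)C | intermediate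

3 | (3S,5R,6S,3′R,6′R)-5,6-epoxy-5,6-dihydro-β,ε-carotene-3,3′-diyl diacetate (anti-epoxide diacetate; oxirane oxygen on the ring face opposite to the 3-acetoxy group) | CC1=C[C@H](OC(C)=O)CC(C)(C)[C@H]1/C=C/C(C)=C/C=C/C(C)=C/C=C/C=C(C)/C=C/C=C(C)/C=C/[C@@]12O[C@]1(C)C[C@@H](OC(C)=O)CC2(C)C | intermediate (not isolated)

4 | (3S,5R,8S,3′R,6′R)-5,8-epoxy-5,8-dihydro-β,ε-carotene-3,3′-diyl diacetate (polyene chain at C8 cis to the C5 methyl on the dihydrofuran) | CC1=C[C@H](OC(C)=O)CC(C)(C)[C@H]1/C=C/C(C)=C/C=C/C(C)=C/C=C/C=C(C)/C=C/C=C(\C)[C@@H]1C=C2C(C)(C)C[C@H](OC(C)=O)C[C@@]2(C)O1 | intermediate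

5 | (3S,5R,8S,3′R,6′R)-5,8-epoxy-5,8-dihydro-β,ε-carotene-3,3′-diol (CNP0219251.2) | CC1=C[C@H](O)CC(C)(C)[C@H]1/C=C/C(C)=C/C=C/C(C)=C/C=C/C=C(C)/C=C/C=C(\C)[C@@H]1C=C2C(C)(C)C[C@H](O)C[C@@]2(C)O1 | target

**Step count**

Total steps: 3. Longest linear sequence: 3 steps (1 → 2 → 4 → 5).

**Steps most likely to fail (the route has three steps; ranked)**

1. Step 2.
   - C5 is set only by substrate control. The pseudoaxial C1 methyl shields the anti face, so the wanted anti epoxide is expected to be the minor isomer (about one quarter to one half). This costs yield, not identity, because the four furanoid diacetates are separable.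
   - The level and sense of induction at C8 by the chiral acid are untested.
   - Over-oxidation of the polyene is possible.
   - Fallback, setting out from 2 and coming back at 4: give up catalyst control and the single flask. Epoxidise 2 with mCPBA in CH2Cl2 over aqueous NaHCO3 at 0 °C. Isolate the anti epoxide 3 by chromatography on Et3N-deactivated SiO2 and discard the syn epoxide. Rearrange 3 with 0.01 M HCl in Et2O at 0 °C. This classical treatment gives 4 together with about the same amount of its C8 epimer, flavoxanthin diacetate F1. The two are separated by HPLC, and flavoxanthin diacetate F1 is returned to the same acid, which re-ionises the C8–O bond and re-equilibrates C8, so repeated cycles converge on 4.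

2. Step 3.
   - The free furanoid diol is the most air- and light-sensitive compound of the route, and prolonged base contact can cause E/Z isomerisation and oxidative loss.
   - Fallback, setting out from 4 and coming back at 5: replace transesterification by hydride cleavage of the esters. Use LiAlH4 in Et2O–THF at −20 °C for a few minutes and quench with Na2SO4·10H2O. The dihydrofuran and the polyene are inert to hydride. No new compound is made (F0).

3. Step 1.
   - The acetylation itself is reliable. The risk is that the acetates prove unsuitable in step 2, through poor solubility at −40 °C or acid-induced loss of the allylic 3′-acetate.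
   - Fallback, setting out from 1 and coming back at 5: change the protecting group. TBSCl and imidazole in DMF at 20 °C give lutein bis(tert-butyldimethylsilyl) ether F2. The conditions of step 2 then lead, through the anti-epoxide bis(tert-butyldimethylsilyl) ether F3 (not isolated), to the bis(tert-butyldimethylsilyl) ether F4 of the target. Bu4NF buffered with AcOH in THF at 0 °C frees 5.

**Further compounds**

F1 | step 2 | flavoxanthin diacetate, (3S,5R,8R,3′R,6′R)-5,8-epoxy-5,8-dihydro-β,ε-carotene-3,3′-diyl diacetate | CC1=C[C@H](OC(C)=O)CC(C)(C)[C@H]1/C=C/C(C)=C/C=C/C(C)=C/C=C/C=C(C)/C=C/C=C(\C)[C@H]1C=C2C(C)(C)C[C@H](OC(C)=O)C[C@@]2(C)O1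
F0 | step 3 | none | none
F2 | step 1 | lutein bis(tert-butyldimethylsilyl) ether | CC1=C[C@H](O[Si](C)(C)C(C)(C)C)CC(C)(C)[C@H]1/C=C/C(C)=C/C=C/C(C)=C/C=C/C=C(C)/C=C/C=C(C)/C=C/C1=C(C)C[C@@H](O[Si](C)(C)C(C)(C)C)CC1(C)C
F3 | step 1 | anti-epoxide bis(tert-butyldimethylsilyl) ether, (3S,5R,6S,3′R,6′R) | CC1=C[C@H](O[Si](C)(C)C(C)(C)C)CC(C)(C)[C@H]1/C=C/C(C)=C/C=C/C(C)=C/C=C/C=C(C)/C=C/C=C(C)/C=C/[C@@]12O[C@]1(C)C[C@@H](O[Si](C)(C)C(C)(C)C)CC2(C)C
F4 | step 1 | bis(tert-butyldimethylsilyl) ether of the target, (3S,5R,8S,3′R,6′R) | CC1=C[C@H](O[Si](C)(C)C(C)(C)C)CC(C)(C)[C@H]1/C=C/C(C)=C/C=C/C(C)=C/C=C/C=C(C)/C=C/C=C(\C)[C@@H]1C=C2C(C)(C)C[C@H](O[Si](C)(C)C(C)(C)C)C[C@@]2(C)O1
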